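**Retrosynthetic overview**
- The target is the 4a-epimer of the trans-decalin that a biomimetic intramolecular Diels–Alder reaction delivers, so the cis ring fusion is set last: β-face hydrogenation of a Δ4a,8a-enone.
- That enone comes from the Diels–Alder adduct by Rubottom oxidation (C2–OH), dehydrogenation, dihydroxylation of a 7-methylidene group (C7) and hydroxymethylation of a 4-acetyl group (side chain).
- Rings A and B are closed together, in one step, by the intramolecular Diels–Alder reaction of an (E)-enone tethered to a 2-silyloxydiene; this sets C3 and C4 under control of the C5 methyl group.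
- The tetraene is assembled by HWE, Negishi and HWE couplings from methyl (R)-3-hydroxy-2-methylpropanoate (source of C5 and of the sec-butyl centre), 2,3-dibromopropene and one ketophosphonate used twice.

Assumption: 1, 4 and 5 are taken as commercial; decalins are numbered as in the target (C1 ketone, C2 carbinol, C3 sec-butyl, C4 quaternary, C4a/C8a fusion, C5 methyl, C7 carbinol) and β means the face of 8a-H in 21.

**Step 1**
Reactants: 1 methyl (2R)-3-hydroxy-2-methylpropanoate
Product: 2 methyl (2S)-3-iodo-2-methylpropanoate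
Conditions: I2, PPh3, imidazole, CH2Cl2, 0 → 23 °C
Reagents that add atoms: iodine, II
Why: Appel iodination is an SN2 displacement at the primary carbon, so the stereocentre is untouched (the descriptor changes only through priorities).

**Step 2**
Reactants: 2 methyl (2S)-3-iodo-2-methylpropanoate
Product: 3 methyl (2R)-2-methylbutanoate
Conditions: Me2CuLi (from MeLi, CuI), Et2O, −40 → 0 °C
Reagents that add atoms: lithium dimethylcuprate, [Li+].C[Cu-]C
Why: Gilman cuprate substitution of the primary iodide turns CH2I into ethyl and so creates the (R)-sec-butyl unit without touching the α-centre or the ester.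

**Step 3**
Reactants: 4 diethyl (3-oxobutan-2-yl)phosphonate; 5 2,3-dibromoprop-1-ene
Product: 6 diethyl (6-bromo-3-oxohept-6-en-2-yl)phosphonate
Conditions: NaH, THF, 0 °C; n-BuLi, −78 → 0 °C; then 5, −78 → 0 °C; aqueous work-up
Reagents that add atoms: none
Why: The β-ketophosphonate dianion is alkylated selectively at the terminal (γ) carbon by the allylic bromide.

**Step 4**
Reactants: 3 methyl (2R)-2-methylbutanoate; 6 diethyl (6-bromo-3-oxohept-6-en-2-yl)phosphonate
Product: 8 (6E,8R)-2-bromo-6,8-dimethyldeca-1,6-dien-5-one, via (2R)-2-methylbutanal 7 (not isolated)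
Conditions: i-Bu2AlH, CH2Cl2, −78 °C; then sodium salt of 6 (NaH, THF), −78 → 23 °C
Reagents that add atoms: none
Why: Partial ester reduction and Horner–Wadsworth–Emmons olefination in one pot avoid isolating the volatile, epimerisable aldehyde; the α-methyl ketophosphonate gives the (E)-trisubstituted enone.

**Step 5**
Reactants: 2 methyl (2S)-3-iodo-2-methylpropanoate; 8 (6E,8R)-2-bromo-6,8-dimethyldeca-1,6-dien-5-one
Product: 10 methyl (2R,8E,10R)-2,8,10-trimethyl-4-methylidene-7-oxododec-8-enoate, via methyl (2S)-3-(iodozincio)-2-methylpropanoate 9 (not isolated)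
Conditions: Zn dust (BrCH2CH2Br, TMSCl), THF/DMA, 25 °C; then 8, Pd(PPh3)4 (5 mol %), 40 °C
Reagents that add atoms: none
Why: Negishi sp3–sp2 coupling of the zinc homoenolate with the 2-bromoalkene; the stereocentre is β to zinc and is retained, and alkylzinc iodides do not add to the enone.

**Step 6**
Reactants: 10 methyl (2R,8E,10R)-2,8,10-trimethyl-4-methylidene-7-oxododec-8-enoate
Product: 11 methyl (2R,6Z,8E,10R)-7-[(tert-butyldimethylsilyl)oxy]-2,8,10-trimethyl-4-methylidenedodeca-6,8-dienoate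
Conditions: TBSOTf, Et3N, CH2Cl2, −78 → 0 °C
Reagents that add atoms: tert-butyldimethylsilyl trifluoromethanesulfonate, CC(C)(C)[Si](C)(C)OS(=O)(=O)C(F)(F)F
Why: Soft enolisation of the enone at the α′-CH2 gives the cross-conjugated 2-silyloxydiene, with (6Z) geometry favoured by A(1,3) strain; the ester and the γ sec-butyl C–H are not touched.

**Step 7**
Reactants: 11 methyl (2R,6Z,8E,10R)-7-[(tert-butyldimethylsilyl)oxy]-2,8,10-trimethyl-4-methylidenedodeca-6,8-dienoate
Product: 12 (2R,6Z,8E,10R)-7-[(tert-butyldimethylsilyl)oxy]-2,8,10-trimethyl-4-methylidenedodeca-6,8-dienal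
Conditions: i-Bu2AlH, toluene, −78 °C; Rochelle salt work-up
Reagents that add atoms: none
Why: Partial reduction of the methyl ester stops at the tetrahedral aluminium hemiacetal at −78 °C; the silyl dienol ether is inert.

**Step 8**
Reactants: 12 (2R,6Z,8E,10R)-7-[(tert-butyldimethylsilyl)oxy]-2,8,10-trimethyl-4-methylidenedodeca-6,8-dienal; 4 diethyl (3-oxobutan-2-yl)phosphonate
Product: 13 (3E,5R,9Z,11E,13R)-10-[(tert-butyldimethylsilyl)oxy]-3,5,11,13-tetramethyl-7-methylidenepentadeca-3,9,11-trien-2-one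
Conditions: Ba(OH)2, THF/H2O (40:1), 0 → 23 °C
Reagents that add atoms: none
Why: Horner–Wadsworth–Emmons olefination under mild barium hydroxide conditions gives the (E)-enone without epimerising the α-methyl aldehyde.

**Step 9**
Reactants: 13 (3E,5R,9Z,11E,13R)-10-[(tert-butyldimethylsilyl)oxy]-3,5,11,13-tetramethyl-7-methylidenepentadeca-3,9,11-trien-2-one
Product: 14 4α-acetyl-3α-[(2R)-butan-2-yl]-1-[(tert-butyldimethylsilyl)oxy]-2,4β,5α-trimethyl-7-methylidene-3,4,4a,5,6,7,8,8a-octahydronaphthalene, trans-fused (4aα-H, 8aβ-H, 3β-H)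
Conditions: toluene (0.01 M), BHT, 120 °C, sealed tube
Reagents that add atoms: none
Why: Intramolecular Diels–Alder reaction through the endo (acetyl under the diene) transition state with a chair tether and the C5 methyl equatorial sets C3 and C4 (C4a and C8a are set here but re-set in step 14).

**Step 10**
Reactants: 14 the silyl enol ether adduct above
Product: 16 (2S,3R,4R,4aS,5R,8aS)-4-acetyl-3-[(2R)-butan-2-yl]-2-hydroxy-2,4,5-trimethyl-7-methylideneoctahydronaphthalen-1(2H)-one, via 1β,2β-silyloxy epoxide 15 (not isolated)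
Conditions: DMDO (1.1 equiv), acetone/CH2Cl2, −78 → −20 °C; then aq. HF, MeCN, 0 °C
Reagents that add atoms: dimethyldioxirane, CC1(C)OO1
Why: Rubottom oxidation: the electron-rich enol ether is epoxidised far faster than the 1,1-disubstituted alkene, from the β-face anti to the pseudoaxial 3α-sec-butyl group, which sets the 2β-OH.

**Step 11**
Reactants: 16 the trans-fused ketol above
Product: 17 4α-acetyl-3α-[(2R)-butan-2-yl]-2β-hydroxy-2α,4β,5α-trimethyl-7-methylidene-3,4,5,6,7,8-hexahydronaphthalen-1(2H)-one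
Conditions: IBX (3 equiv), DMSO/toluene (1:2), 80 °C
Reagents that add atoms: none
Why: IBX dehydrogenation can act only at C8a–C4a (C2 is quaternary and the acetyl group has no β-hydrogen), giving the conjugated tetrasubstituted enone and erasing the C4a/C8a configuration.

**Step 12**
Reactants: 17 the Δ4a,8a-enone above
Product: 18 4α-acetyl-3α-[(2R)-butan-2-yl]-2β,7β-dihydroxy-7α-(hydroxymethyl)-2α,4β,5α-trimethyl-3,4,5,6,7,8-hexahydronaphthalen-1(2H)-one
Conditions: OsO4 (2 mol %), NMO, acetone/H2O (9:1), 0 → 23 °C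
Reagents that add atoms: osmium tetroxide (catalyst), O=[Os](=O)(=O)=O; N-methylmorpholine N-oxide, C[N+]1([O-])CCOCC1; water, O
Why: Upjohn dihydroxylation touches only the exocyclic alkene (the enone is tetrasubstituted and electron-poor); OsO4 attacks equatorially from the β-face, anti to the 5α-methyl that A(1,2) strain holds pseudoaxial, giving the 7β-OH.

**Step 13**
Reactants: 18 the enone triol above
Product: 20 3α-[(2R)-butan-2-yl]-2β,7β-dihydroxy-7α-(hydroxymethyl)-4α-(3-hydroxypropanoyl)-2α,4β,5α-trimethyl-3,4,5,6,7,8-hexahydronaphthalen-1(2H)-one, via tetrakis(trimethylsilyl) enol ether 19 (not isolated)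
Conditions: TMSOTf (5 equiv), Et3N, CH2Cl2, −78 → 0 °C; concentrate; then aq. HCHO, Yb(OTf)3 (10 mol %), THF/H2O, 23 °C; citric acid work-up
Reagents that add atoms: formaldehyde, C=O
Why: Mukaiyama aldol hydroxymethylation with aqueous formaldehyde; the methyl ketone is the only carbonyl with α-hydrogens at this stage, and the three hydroxyls are masked in situ as TMS ethers that fall off on work-up.

**Step 14**
Reactants: 20 the enone tetraol above
Product: 21 (2S,3R,4R,4aR,5R,7R,8aS)-3-[(2R)-butan-2-yl]-2,7-dihydroxy-7-(hydroxymethyl)-4-(3-hydroxypropanoyl)-2,4,5-trimethyloctahydronaphthalen-1(2H)-one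
Conditions: H2 (4 atm), 10% Pd on carbon, EtOAc, 23 °C
Reagents that add atoms: none
Why: Heterogeneous syn-hydrogenation from the β-face (the α-face of C4a is flanked by the 5α-methyl and the 4α-acyl group) delivers 4aβ-H and 8aβ-H, the cis ring fusion; neutral conditions avoid epimerising C8a.

**Compound list**
1 | methyl (2R)-3-hydroxy-2-methylpropanoate | COC(=O)[C@H](C)CO | starting material
2 | methyl (2S)-3-iodo-2-methylpropanoate | COC(=O)[C@H](C)CI | intermediate
3 | methyl (2R)-2-methylbutanoate | CC[C@@H](C)C(=O)OC | intermediate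
4 | diethyl (3-oxobutan-2-yl)phosphonate (racemic) | CCOP(=O)(OCC)C(C)C(C)=O | starting material
5 | 2,3-dibromoprop-1-ene | BrCC(Br)=C | starting material
6 | diethyl (6-bromo-3-oxohept-6-en-2-yl)phosphonate (racemic) | CCOP(=O)(OCC)C(C)C(=O)CCC(Br)=C | intermediate
7 | (2R)-2-methylbutanal | CC[C@@H](C)C=O | intermediate (not isolated)
8 | (6E,8R)-2-bromo-6,8-dimethyldeca-1,6-dien-5-one | CC[C@@H](C)/C=C(\C)C(=O)CCC(Br)=C | intermediate
9 | methyl (2S)-3-(iodozincio)-2-methylpropanoate | COC(=O)[C@H](C)C[Zn]I | intermediate (not isolated)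
10 | methyl (2R,8E,10R)-2,8,10-trimethyl-4-methylidene-7-oxododec-8-enoate | COC(=O)[C@H](C)CC(=C)CCC(=O)/C(C)=C/[C@H](C)CC | intermediate
11 | methyl (2R,6Z,8E,10R)-7-[(tert-butyldimethylsilyl)oxy]-2,8,10-trimethyl-4-methylidenedodeca-6,8-dienoate | COC(=O)[C@H](C)CC(=C)C/C=C(\O[Si](C)(C)C(C)(C)C)/C(C)=C/[C@H](C)CC | intermediate
12 | (2R,6Z,8E,10R)-7-[(tert-butyldimethylsilyl)oxy]-2,8,10-trimethyl-4-methylidenedodeca-6,8-dienal | O=C[C@H](C)CC(=C)C/C=C(\O[Si](C)(C)C(C)(C)C)/C(C)=C/[C@H](C)CC | intermediate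
13 | (3E,5R,9Z,11E,13R)-10-[(tert-butyldimethylsilyl)oxy]-3,5,11,13-tetramethyl-7-methylidenepentadeca-3,9,11-trien-2-one | CC(=O)/C(C)=C/[C@H](C)CC(=C)C/C=C(\O[Si](C)(C)C(C)(C)C)/C(C)=C/[C@H](C)CC | intermediate
14 | trans-fused Diels–Alder adduct, 1-silyloxy-1-ene (4aα-H, 8aβ-H, 3α-sec-butyl, 4β-CH3, 4α-acetyl, 5α-CH3) | CC[C@@H](C)[C@@H]1[C@](C)(C(C)=O)[C@H]2[C@H](C)CC(=C)C[C@@H]2C(O[Si](C)(C)C(C)(C)C)=C1C | intermediate
15 | 1β,2β-epoxide of 14 (1-silyloxy oxirane) | CC[C@@H](C)[C@@H]1[C@](C)(C(C)=O)[C@H]2[C@H](C)CC(=C)C[C@@H]2[C@]3(O[Si](C)(C)C(C)(C)C)[C@@]1(C)O3 | intermediate (not isolated)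
16 | (2S,3R,4R,4aS,5R,8aS)-4-acetyl-3-[(2R)-butan-2-yl]-2-hydroxy-2,4,5-trimethyl-7-methylideneoctahydronaphthalen-1(2H)-one | CC[C@@H](C)[C@@H]1[C@](C)(C(C)=O)[C@H]2[C@H](C)CC(=C)C[C@@H]2C(=O)[C@@]1(C)O | intermediate
17 | Δ4a,8a-enone: 4α-acetyl-3α-[(2R)-butan-2-yl]-2β-hydroxy-2α,4β,5α-trimethyl-7-methylidene-3,4,5,6,7,8-hexahydronaphthalen-1(2H)-one | CC[C@@H](C)[C@@H]1[C@](C)(C(C)=O)C2=C(C(=O)[C@@]1(C)O)CC(=C)C[C@H]2C | intermediate
18 | 7β-hydroxy-7α-(hydroxymethyl) derivative of 17 | CC[C@@H](C)[C@@H]1[C@](C)(C(C)=O)C2=C(C(=O)[C@@]1(C)O)C[C@@](O)(CO)C[C@H]2C | intermediate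
19 | tris-O-TMS ether of 18 with the acetyl group as its TMS enol ether | CC[C@@H](C)[C@@H]1[C@](C)(C(=C)O[Si](C)(C)C)C2=C(C(=O)[C@@]1(C)O[Si](C)(C)C)C[C@@](O[Si](C)(C)C)(CO[Si](C)(C)C)C[C@H]2C | intermediate (not isolated)
20 | Δ4a,8a-enone with the complete side chain: 4α-(3-hydroxypropanoyl) analogue of 18 | CC[C@@H](C)[C@@H]1[C@](C)(C(=O)CCO)C2=C(C(=O)[C@@]1(C)O)C[C@@](O)(CO)C[C@H]2C | intermediate
21 | (2S,3R,4R,4aR,5R,7R,8aS)-3-[(2R)-butan-2-yl]-2,7-dihydroxy-7-(hydroxymethyl)-4-(3-hydroxypropanoyl)-2,4,5-trimethyloctahydronaphthalen-1(2H)-one | CC[C@@H](C)[C@@H]1[C@](C)(C(=O)CCO)[C@@H]2[C@H](C)C[C@](O)(CO)C[C@@H]2C(=O)[C@@]1(C)O | target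

**Totals and risks**
Total step count: 14. Longest linear sequence: 13 steps (1 → 2 → 3 → 8 → 10 → 11 → 12 → 13 → 14 → 16 → 17 → 18 → 20 → 21).

The three steps most likely to fail:

Step 11 (dehydrogenation). The α-hydrogen is tertiary and hindered, and loss of a C8 hydrogen instead of the C4a hydrogen would give the wrong enone. The fallback sets out from 16: silylation with TMSOTf/Et3N gives the tris(trimethylsilyl) bis(enol ether) F1, in which the ring enol ether C1=C8a is fixed by the substitution pattern. Saegusa–Ito oxidation with Pd(OAc)2 in MeCN then oxidises the ring enol ether; the acetyl enol ether has no β-hydrogen and is hydrolysed, with the 2-O-TMS group, on citric acid work-up. The route is rejoined at 17.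

Step 13 (late hydroxymethylation on a polyol). Over-silylation, γ-enolisation of the ring enone or double aldol could erode the yield. The fallback sets out from 12 and carries the oxygenated two-carbon arm from the start. The dianion of 4 is alkylated with benzyl chloromethyl ether to diethyl [5-(benzyloxy)-3-oxopentan-2-yl]phosphonate F2, and HWE with 12 gives the benzyloxy trienone F3. The Diels–Alder reaction gives the adduct F4, and Rubottom oxidation through the silyloxy epoxide F5 gives the ketol F6. Excess IBX desaturates both ketones to the bis-enone F7 (ring Δ4a,8a-enone plus an (E)-3-(benzyloxy)acryloyl arm), and OsO4/NMO gives the diol F8. The final H2, Pd on carbon step saturates both C=C bonds and cleaves the benzyl ether, rejoining the route at 21.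

Step 14 (hydrogenation of a tetrasubstituted enone next to a quaternary carbon, with the face set only by sterics). The fallback sets out from 18 and reduces before the aldol, under hydroxyl direction. [Ir(cod)(PCy3)(py)]PF6 and H2 in CH2Cl2, guided by the 2β- and 7β-hydroxyls, give the cis-fused methyl ketone F9. Kinetic silylation (TMSOTf/Et3N, −78 °C, methyl ketone only) gives the silyl enol ether F10, and aqueous HCHO/Yb(OTf)3 rejoins the route at 21.

**Further compounds**
F1 | step 11 | 2-O-TMS, 1-(trimethylsilyloxy)-1(8a)-ene, acetyl TMS enol ether derivative of 16 | CC[C@@H](C)[C@@H]1[C@](C)(C(=C)O[Si](C)(C)C)[C@H]2[C@H](C)CC(=C)CC2=C(O[Si](C)(C)C)[C@@]1(C)O[Si](C)(C)C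
F2 | step 13 | diethyl [5-(benzyloxy)-3-oxopentan-2-yl]phosphonate | CCOP(=O)(OCC)C(C)C(=O)CCOCc1ccccc1
F3 | step 13 | (4E,6R,10Z,12E,14R)-1-(benzyloxy)-11-[(tert-butyldimethylsilyl)oxy]-4,6,12,14-tetramethyl-8-methylidenehexadeca-4,10,12-trien-3-one | O=C(CCOCc1ccccc1)/C(C)=C/[C@H](C)CC(=C)C/C=C(\O[Si](C)(C)C(C)(C)C)/C(C)=C/[C@H](C)CC
F4 | step 13 | 4α-[3-(benzyloxy)propanoyl] analogue of 14 | CC[C@@H](C)[C@@H]1[C@](C)(C(=O)CCOCc3ccccc3)[C@H]2[C@H](C)CC(=C)C[C@@H]2C(O[Si](C)(C)C(C)(C)C)=C1C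
F5 | step 13 | 1β,2β-silyloxy epoxide of F4 | CC[C@@H](C)[C@@H]1[C@](C)(C(=O)CCOCc4ccccc4)[C@H]2[C@H](C)CC(=C)C[C@@H]2[C@]3(O[Si](C)(C)C(C)(C)C)[C@@]1(C)O3
F6 | step 13 | 4α-[3-(benzyloxy)propanoyl] analogue of 16 | CC[C@@H](C)[C@@H]1[C@](C)(C(=O)CCOCc3ccccc3)[C@H]2[C@H](C)CC(=C)C[C@@H]2C(=O)[C@@]1(C)O
F7 | step 13 | 4α-[(E)-3-(benzyloxy)acryloyl] analogue of 17 | CC[C@@H](C)[C@@H]1[C@](C)(C(=O)/C=C/OCc3ccccc3)C2=C(C(=O)[C@@]1(C)O)CC(=C)C[C@H]2C
F8 | step 13 | 4α-[(E)-3-(benzyloxy)acryloyl] analogue of 18 | CC[C@@H](C)[C@@H]1[C@](C)(C(=O)/C=C/OCc3ccccc3)C2=C(C(=O)[C@@]1(C)O)C[C@@](O)(CO)C[C@H]2C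
F9 | step 14 | cis-fused (4aβ-H, 8aβ-H) 4α-acetyl analogue of 21 | CC[C@@H](C)[C@@H]1[C@](C)(C(C)=O)[C@@H]2[C@H](C)C[C@](O)(CO)C[C@@H]2C(=O)[C@@]1(C)O
F10 | step 14 | tris-O-TMS ether of F9 with the acetyl group as its TMS enol ether | CC[C@@H](C)[C@@H]1[C@](C)(C(=C)O[Si](C)(C)C)[C@@H]2[C@H](C)C[C@](O[Si](C)(C)C)(CO[Si](C)(C)C)C[C@@H]2C(=O)[C@@]1(C)O[Si](C)(C)C
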